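Ring C of the flavanone is cut at three bonds. Its carbonyl carbon C4' sits between C4a' of the phloroglucinol ring A and the two-carbon unit C3'–C2' carried by C5 of the dihydrobenzofuran, and O1' sits on the neighbouring ring-A carbon C8a'. This is the pattern of an ortho-iodophenol, carbon monoxide and a terminal alkyne. One palladium-catalysed carbonylative annulation joins C4a'–C4', C4'–C3' and O1'–C2' and closes the pyranone as a flavone, so the epimerisable C2' stays flat until a late enantioselective hydrogenation. The alkyne partner is the fully benzylated (2R,3S)-5-ethynyl-2,3-dihydrobenzofuran, built by an Evans aldol and an acid-triggered ring closure.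

Key step: step 13

Remarks
- Unprimed locants refer to the dihydrobenzofuran, primed locants to the chromanone.
- Assumption: 3,5-bis(benzyloxy)phenol, 4-(benzyloxy)-3-methoxybenzaldehyde and (R)-4-benzyl-2-oxazolidinone are bought as catalogue compounds.
- Copper is kept out of the key step, because a copper acetylide opens the carbon monoxide-free coupling that ends in a 2-arylbenzofuran.

Step 1
Reactants: 1 2,3-dihydroxybenzaldehyde
Product: 2 5-bromo-2,3-dihydroxybenzaldehyde
Conditions: Br2 (1.0 equiv), AcOH, 10 °C → rt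
Reagents that add atoms: bromine, BrBr
Why: Electrophilic aromatic bromination should go to C5, the one position that is para to a hydroxyl group (2-OH) and meta to the deactivating formyl group.

Step 2
Reactants: 2 5-bromo-2,3-dihydroxybenzaldehyde
Product: 3 5-bromo-2,3-bis(methoxymethoxy)benzaldehyde
Conditions: MOMCl (3 equiv), i-Pr2NEt (4 equiv), Bu4NI (cat.), CH2Cl2, 0 → 40 °C
Reagents that add atoms: chloromethyl methyl ether, COCCl
Why: Williamson-type O-alkylation of both phenols (the chelated 2-OH needs the excess reagent and gentle warming) installs acetal ethers that survive base, hydride and boron enolate chemistry and fall off in the acid step that closes the ring.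

Step 3
Reactants: 3 5-bromo-2,3-bis(methoxymethoxy)benzaldehyde
Product: 5 2-[5-bromo-2,3-bis(methoxymethoxy)phenyl]acetonitrile, via tosylvinyl formamide 4 (not isolated)
Conditions: TosMIC (1.2 equiv), t-BuOK (2.4 equiv), DME, −50 °C; then MeOH, reflux
Reagents that add atoms: tosylmethyl isocyanide (TosMIC), Cc1ccc(cc1)S(=O)(=O)C[N+]#[C-]
Why: Van Leusen reductive cyanation: the TosMIC anion adds to the aldehyde, the oxazoline adduct opens under the excess base to the N-formyl enamide 4, and methanolysis with loss of sulfinate leaves the nitrile one carbon longer than the aldehyde, the low temperature of the addition holding back oxazole formation.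

Step 4
Reactants: 5 2-[5-bromo-2,3-bis(methoxymethoxy)phenyl]acetonitrile
Product: 6 2-[5-bromo-2,3-bis(methoxymethoxy)phenyl]acetic acid
Conditions: KOH (6 equiv), EtOH/H2O (3:1), reflux; then 1 M HCl to pH 3–4, 0 °C
Reagents that add atoms: water, O; potassium hydroxide, [K+].[OH-]
Why: Alkaline nitrile hydrolysis leaves the acetal ethers and the unactivated aryl bromide untouched, and the cold acidification only protonates the carboxylate.

Step 5
Reactants: 6 2-[5-bromo-2,3-bis(methoxymethoxy)phenyl]acetic acid; 7 (R)-4-benzyl-2-oxazolidinone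
Product: 9 (4R)-4-benzyl-3-{2-[5-bromo-2,3-bis(methoxymethoxy)phenyl]acetyl}oxazolidin-2-one, via mixed pivalic anhydride 8 (not isolated)
Conditions: PivCl (1.1 equiv), Et3N (2.5 equiv), THF, −20 °C; then 7, LiCl (1.1 equiv), −20 °C → rt
Reagents that add atoms: none
Why: N-Acylation of the auxiliary through a mixed anhydride, in which the tert-butyl group blocks the pivaloyl carbonyl so that the lithium-chelated oxazolidinone attacks the arylacetyl carbonyl.

Step 6
Reactants: 9 N-arylacetyl oxazolidinone; 10 4-(benzyloxy)-3-methoxybenzaldehyde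
Product: 12 (2R,3R) syn aldol adduct (full name in the list), via Z boron enolate 11 (not isolated)
Conditions: n-Bu2BOTf (1.2 equiv), i-Pr2NEt (1.4 equiv), CH2Cl2, −78 → 0 °C; 10, −78 → 0 °C; then pH 7 buffer, MeOH, 30% H2O2, 0 °C
Reagents that add atoms: none
Why: Evans syn aldol addition: soft enolisation gives the Z boron enolate 11, which reacts through a closed chair transition state on the face remote from the benzyl group of the auxiliary, so that the (R)-auxiliary fixes the aryl-bearing carbon as R (it becomes C3, named S once the imide is reduced) and the carbinol carbon as R.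

Step 7
Reactants: 12 syn aldol adduct
Product: 13 (1R,2S)-1-[4-(benzyloxy)-3-methoxyphenyl]-2-[5-bromo-2,3-bis(methoxymethoxy)phenyl]propane-1,3-diol
Conditions: LiBH4 (2.5 equiv), MeOH (2.5 equiv), THF, 0 °C
Reagents that add atoms: none
Why: Borohydride reduction of the exocyclic imide carbonyl (reductive auxiliary cleavage) should give the primary alcohol at 0 °C without retro-aldol cleavage or epimerisation and return the oxazolidinone.

Step 8
Reactants: 13 bis-MOM diol
Product: 15 (2R,3S)-2-[4-(benzyloxy)-3-methoxyphenyl]-5-bromo-3-(hydroxymethyl)-2,3-dihydro-1-benzofuran-7-ol, via catechol diol 14 (not isolated)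
Conditions: HCl (1.25 M in MeOH), THF, 0 → 45 °C
Reagents that add atoms: none
Why: Acidic methanolysis frees both phenols (14), the electron-rich benzylic alcohol then ionises (SN1) and the adjacent phenol captures the cation in a 5-exo closure on the face that puts the aryl group trans to the hydroxymethyl group of the untouched C3, which sets C2 as R.

Step 9
Reactants: 15 bromo dihydrobenzofuran phenol alcohol
Product: 16 (2R,3S)-7-(benzyloxy)-2-[4-(benzyloxy)-3-methoxyphenyl]-3-[(benzyloxy)methyl]-5-bromo-2,3-dihydro-1-benzofuran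
Conditions: NaH (2.6 equiv), BnBr (2.5 equiv), Bu4NI (cat.), DMF, 0 °C → rt
Reagents that add atoms: benzyl bromide, BrCc1ccccc1
Why: Williamson etherification of the phenoxide and the primary alkoxide in one pot, under which neither ring stereocentre is acidic.

Step 10
Reactants: 16 tribenzyl bromo dihydrobenzofuran
Product: 17 (2R,3S)-7-(benzyloxy)-2-[4-(benzyloxy)-3-methoxyphenyl]-3-[(benzyloxy)methyl]-5-[(trimethylsilyl)ethynyl]-2,3-dihydro-1-benzofuran
Conditions: TMS-acetylene (2 equiv), PdCl2(PhCN)2 (3 mol%), [HP(t-Bu)3]BF4 (6 mol%), CuI (2 mol%), i-Pr2NH, dioxane, rt → 50 °C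
Reagents that add atoms: trimethylsilylacetylene, C#C[Si](C)(C)C
Why: Sonogashira coupling, in which the bulky electron-rich phosphine lets zerovalent palladium insert into the electron-rich aryl bromide near room temperature.

Step 11
Reactants: 17 silyl alkyne
Product: 18 (2R,3S)-7-(benzyloxy)-2-[4-(benzyloxy)-3-methoxyphenyl]-3-[(benzyloxy)methyl]-5-ethynyl-2,3-dihydro-1-benzofuran
Conditions: K2CO3 (0.2 equiv), MeOH/THF (1:1), rt
Reagents that add atoms: none
Why: Methoxide-induced protodesilylation of the alkynylsilane, to which the ethers and both stereocentres are inert.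

Step 12
Reactants: 19 3,5-bis(benzyloxy)phenol
Product: 20 3,5-bis(benzyloxy)-2-iodophenol
Conditions: NIS (1.0 equiv), CH2Cl2, −40 → 0 °C
Reagents that add atoms: N-iodosuccinimide, O=C1CCC(=O)N1I
Why: Electrophilic aromatic iodination of the activated ring, directed mainly to one of the two equivalent carbons ortho to the free hydroxyl (less hindered than the carbon between the two benzyloxy groups), with one equivalent of reagent at low temperature to limit di-iodination and chromatography to remove the para isomer.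

Step 13
Reactants: 18 5-ethynyl dihydrobenzofuran; 20 3,5-bis(benzyloxy)-2-iodophenol (1.3 equiv); 21 carbon monoxide
Product: 24 pentabenzyl flavone (full name in the list), via ynone 22 (not isolated), via enaminone 23 (not isolated)
Conditions: PdCl2(dppf) (5 mol%), CO (20 bar), degassed Et2NH, 120 °C, autoclave, no copper salt
Reagents that add atoms: none
Why: Zerovalent palladium (formed from PdCl2(dppf) in the amine) inserts into the C–I bond of 20, carbon monoxide inserts to give the aroyl-palladium species, and the amine-deprotonated alkyne 18 is transferred and reductively eliminated, which makes C4a'–C4' and C4'–C3' in ynone 22. Diethylamine then adds across the ynone to enaminone 23, and the ortho phenol displaces the amine at C2' by addition–elimination, which makes O1'–C2' and releases the flavone. The closest known reaction type is the palladium-catalysed carbonylative coupling of o-iodophenols with terminal alkynes in a secondary amine, which gives flavones and chromones. Ring C closes in the 6-endo mode (formally 6-endo-dig on the ynone, in practice 6-endo-trig on the enaminone); no stereocentre is created, and the non-acidic C2 and C3 of the dihydrobenzofuran are spectators. The step needs 6-endo over 5-exo closure (flavone, not aurone), secured by the enaminone, whose amine-bearing carbon is the only electrophilic site, and it needs carbon monoxide uptake to outrun direct alkynylation, secured by the pressure and by leaving copper out.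

Step 14
Reactants: 24 pentabenzyl flavone
Product: 26 pentabenzyl (2'S)-flavanone (full name in the list), via flavan-4-ol 25 (not isolated)
Conditions: [Ru(cod)(2-methylallyl)2] (5 mol%), 1,3-bis[(R)-1-(naphthalen-1-yl)ethyl]-4,5-dihydroimidazolium tetrafluoroborate (10 mol%), t-BuOK (15 mol%), hexane, 70 °C (catalyst formation); 24, H2 (100 bar), toluene, rt → 40 °C; crude product: Dess–Martin periodinane (1.5 equiv), CH2Cl2, 0 °C → rt
Reagents that add atoms: none
Why: Asymmetric hydrogenation of the flavone C2'=C3' bond by a chiral ruthenium bis(carbene) catalyst, whose C2-symmetric pocket selects the alkene face and so sets C2' as S (the antipodal carbene salt is the switch if the sense proves opposite), while the portion over-reduced to flavan-4-ol 25 keeps that C2' configuration and is returned to the ketone by Dess–Martin oxidation.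

Step 15
Reactants: 26 pentabenzyl (2'S)-flavanone
Product: 27 silyhermin B
Conditions: H2 (1 atm), Pd(OH)2/C (20 wt%), EtOAc/MeOH (1:1), rt, stopped at full debenzylation
Reagents that add atoms: none
Why: Hydrogenolysis of the five O-benzyl groups under neutral conditions, which spare the acid- and base-labile C2', since benzyl ethers are cleaved much faster than the secondary benzylic ring ethers at C2 and C2' or the chelated aryl ketone.

Compound list
1 | 2,3-dihydroxybenzaldehyde | O=Cc1cccc(O)c1O | starting material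
2 | 5-bromo-2,3-dihydroxybenzaldehyde | O=Cc1cc(Br)cc(O)c1O | intermediate
3 | 5-bromo-2,3-bis(methoxymethoxy)benzaldehyde | O=Cc1cc(Br)cc(OCOC)c1OCOC | intermediate
4 | N-{2-[5-bromo-2,3-bis(methoxymethoxy)phenyl]-1-tosylethenyl}formamide (alkene geometry not defined) | O=CNC(=Cc1cc(Br)cc(OCOC)c1OCOC)S(=O)(=O)c1ccc(C)cc1 | intermediate (not isolated)
5 | 2-[5-bromo-2,3-bis(methoxymethoxy)phenyl]acetonitrile | N#CCc1cc(Br)cc(OCOC)c1OCOC | intermediate
6 | 2-[5-bromo-2,3-bis(methoxymethoxy)phenyl]acetic acid | OC(=O)Cc1cc(Br)cc(OCOC)c1OCOC | intermediate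
7 | (R)-4-benzyl-2-oxazolidinone | O=C1N[C@H](Cc2ccccc2)CO1 | starting material
8 | 2-[5-bromo-2,3-bis(methoxymethoxy)phenyl]acetic pivalic anhydride | CC(C)(C)C(=O)OC(=O)Cc1cc(Br)cc(OCOC)c1OCOC | intermediate (not isolated)
9 | (4R)-4-benzyl-3-{2-[5-bromo-2,3-bis(methoxymethoxy)phenyl]acetyl}oxazolidin-2-one | O=C1OC[C@@H](Cc2ccccc2)N1C(=O)Cc1cc(Br)cc(OCOC)c1OCOC | intermediate
10 | 4-(benzyloxy)-3-methoxybenzaldehyde | COc1cc(C=O)ccc1OCc1ccccc1 | starting material
11 | Z dibutylboron enolate of 9 | CCCCB(CCCC)O/C(=C\c1cc(Br)cc(OCOC)c1OCOC)N1C(=O)OC[C@H]1Cc1ccccc1 | intermediate (not isolated)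
12 | (4R)-4-benzyl-3-{(2R,3R)-3-[4-(benzyloxy)-3-methoxyphenyl]-2-[5-bromo-2,3-bis(methoxymethoxy)phenyl]-3-hydroxypropanoyl}oxazolidin-2-one | O=C1OC[C@@H](Cc2ccccc2)N1C(=O)[C@H](c1cc(Br)cc(OCOC)c1OCOC)[C@@H](O)c1ccc(OCc2ccccc2)c(OC)c1 | intermediate
13 | (1R,2S)-1-[4-(benzyloxy)-3-methoxyphenyl]-2-[5-bromo-2,3-bis(methoxymethoxy)phenyl]propane-1,3-diol | OC[C@H](c1cc(Br)cc(OCOC)c1OCOC)[C@@H](O)c1ccc(OCc2ccccc2)c(OC)c1 | intermediate
14 | (1R,2S)-1-[4-(benzyloxy)-3-methoxyphenyl]-2-(5-bromo-2,3-dihydroxyphenyl)propane-1,3-diol | OC[C@H](c1cc(Br)cc(O)c1O)[C@@H](O)c1ccc(OCc2ccccc2)c(OC)c1 | intermediate (not isolated)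
15 | (2R,3S)-2-[4-(benzyloxy)-3-methoxyphenyl]-5-bromo-3-(hydroxymethyl)-2,3-dihydro-1-benzofuran-7-ol (trans) | COc1cc([C@@H]2Oc3c(O)cc(Br)cc3[C@H]2CO)ccc1OCc1ccccc1 | intermediate
16 | (2R,3S)-7-(benzyloxy)-2-[4-(benzyloxy)-3-methoxyphenyl]-3-[(benzyloxy)methyl]-5-bromo-2,3-dihydro-1-benzofuran | COc1cc([C@@H]2Oc3c(OCc4ccccc4)cc(Br)cc3[C@H]2COCc2ccccc2)ccc1OCc1ccccc1 | intermediate
17 | (2R,3S)-7-(benzyloxy)-2-[4-(benzyloxy)-3-methoxyphenyl]-3-[(benzyloxy)methyl]-5-[(trimethylsilyl)ethynyl]-2,3-dihydro-1-benzofuran | COc1cc([C@@H]2Oc3c(OCc4ccccc4)cc(C#C[Si](C)(C)C)cc3[C@H]2COCc2ccccc2)ccc1OCc1ccccc1 | intermediate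
18 | (2R,3S)-7-(benzyloxy)-2-[4-(benzyloxy)-3-methoxyphenyl]-3-[(benzyloxy)methyl]-5-ethynyl-2,3-dihydro-1-benzofuran | COc1cc([C@@H]2Oc3c(OCc4ccccc4)cc(C#C)cc3[C@H]2COCc2ccccc2)ccc1OCc1ccccc1 | intermediate (key-step precursor)
19 | 3,5-bis(benzyloxy)phenol | Oc1cc(OCc2ccccc2)cc(OCc2ccccc2)c1 | starting material
20 | 3,5-bis(benzyloxy)-2-iodophenol | Oc1cc(OCc2ccccc2)cc(OCc2ccccc2)c1I | intermediate
21 | carbon monoxide | [C-]#[O+] | starting material
22 | 1-[2,4-bis(benzyloxy)-6-hydroxyphenyl]-3-[(2R,3S)-7-(benzyloxy)-2-[4-(benzyloxy)-3-methoxyphenyl]-3-[(benzyloxy)methyl]-2,3-dihydro-1-benzofuran-5-yl]prop-2-yn-1-one | COc1cc([C@@H]2Oc3c(OCc4ccccc4)cc(C#CC(=O)c4c(O)cc(OCc5ccccc5)cc4OCc4ccccc4)cc3[C@H]2COCc2ccccc2)ccc1OCc1ccccc1 | intermediate (not isolated)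
23 | 1-[2,4-bis(benzyloxy)-6-hydroxyphenyl]-3-(diethylamino)-3-[(2R,3S)-7-(benzyloxy)-2-[4-(benzyloxy)-3-methoxyphenyl]-3-[(benzyloxy)methyl]-2,3-dihydro-1-benzofuran-5-yl]prop-2-en-1-one (alkene geometry not defined) | COc1cc([C@@H]2Oc3c(OCc4ccccc4)cc(C(=CC(=O)c4c(O)cc(OCc5ccccc5)cc4OCc4ccccc4)N(CC)CC)cc3[C@H]2COCc2ccccc2)ccc1OCc1ccccc1 | intermediate (not isolated)
24 | 5,7-bis(benzyloxy)-2-[(2R,3S)-7-(benzyloxy)-2-[4-(benzyloxy)-3-methoxyphenyl]-3-[(benzyloxy)methyl]-2,3-dihydro-1-benzofuran-5-yl]-4H-chromen-4-one | COc1cc([C@@H]2Oc3c(OCc4ccccc4)cc(-c4cc(=O)c5c(OCc6ccccc6)cc(OCc6ccccc6)cc5o4)cc3[C@H]2COCc2ccccc2)ccc1OCc1ccccc1 | intermediate (key-step product)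
25 | (2S,4S)-5,7-bis(benzyloxy)-2-[(2R,3S)-7-(benzyloxy)-2-[4-(benzyloxy)-3-methoxyphenyl]-3-[(benzyloxy)methyl]-2,3-dihydro-1-benzofuran-5-yl]-3,4-dihydro-2H-chromen-4-ol (2,4-cis expected; C4' is erased on oxidation) | COc1cc([C@@H]2Oc3c(OCc4ccccc4)cc([C@@H]4C[C@H](O)c5c(OCc6ccccc6)cc(OCc6ccccc6)cc5O4)cc3[C@H]2COCc2ccccc2)ccc1OCc1ccccc1 | intermediate (not isolated)
26 | (2S)-5,7-bis(benzyloxy)-2-[(2R,3S)-7-(benzyloxy)-2-[4-(benzyloxy)-3-methoxyphenyl]-3-[(benzyloxy)methyl]-2,3-dihydro-1-benzofuran-5-yl]-2,3-dihydro-4H-chromen-4-one | COc1cc([C@@H]2Oc3c(OCc4ccccc4)cc([C@@H]4CC(=O)c5c(OCc6ccccc6)cc(OCc6ccccc6)cc5O4)cc3[C@H]2COCc2ccccc2)ccc1OCc1ccccc1 | intermediate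
27 | silyhermin B, (2S)-5,7-dihydroxy-2-[(2R,3S)-7-hydroxy-2-(4-hydroxy-3-methoxyphenyl)-3-(hydroxymethyl)-2,3-dihydro-1-benzofuran-5-yl]-2,3-dihydro-4H-chromen-4-one | COc1cc([C@@H]2Oc3c(O)cc([C@@H]4CC(=O)c5c(O)cc(O)cc5O4)cc3[C@H]2CO)ccc1O | target

Total step count: 15. Longest linear sequence: 14 steps (steps 1–11, then 13, 14 and 15); step 12 is the one-step side branch.

Steps most likely to fail

1. Step 14. The alkene face may be poorly discriminated, because the C5' benzyloxy group crowds the carbonyl next to the C2'=C3' bond and the two remote ring stereocentres give no help. Fallback (kinetic resolution in place of face-selective hydrogenation): set out from 24 and reduce without face control, using the same ruthenium precursor with the achiral carbene from 1,3-dicyclohexylimidazolium chloride, then Dess–Martin oxidation. This gives the 2'-epimeric mixture 5,7-bis(benzyloxy)-2-[(2R,3S)-dihydrobenzofuran-5-yl]chroman-4-one F1. F1 is then submitted to Noyori–Ikariya transfer hydrogenation (RuCl[(R,R)-TsDPEN](p-cymene), HCO2H/Et3N 5:2, EtOAc, rt). By analogy with aryl ketone reductions this should consume the 2'R epimer as the (2'R,4'R)-cis-flavan-4-ol F2 and leave the 2'S ketone, which is compound 26, where the route is rejoined. The antipodal catalyst is used if the sense is reversed.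

2. Step 13. The aroyl-palladium intermediate may be intercepted by diethylamine (amide formation), the alkyne may couple without carbon monoxide and close to a 2-arylbenzofuran, or oxidative addition at the doubly ortho-substituted iodide may be slow. Fallback (carbon monoxide-free chalcone route): set out from bromide 16. Bromine–lithium exchange and formylation (n-BuLi, THF, −78 °C; DMF) give (2R,3S)-7-(benzyloxy)-2-[4-(benzyloxy)-3-methoxyphenyl]-3-[(benzyloxy)methyl]-2,3-dihydro-1-benzofuran-5-carbaldehyde F3. Claisen–Schmidt condensation (KOH, EtOH/THF, rt) with 1-[2,4-bis(benzyloxy)-6-hydroxyphenyl]ethanone F4 (from 2',4',6'-trihydroxyacetophenone, BnBr, K2CO3, DMF) gives the (E)-2'-hydroxychalcone F5. Oxidative cyclisation (I2 10 mol%, DMSO, 120 °C) returns to flavone 24.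

3. Step 15. Over-reduction may occur: hydrogenolytic opening of the benzylic ring bonds C2–O1 or C2'–O1', or reduction of the C4' carbonyl, before the slower alkyl benzyl ether has gone. Fallback (non-reductive debenzylation): treat 26 with BCl3 and pentamethylbenzene as benzyl cation scavenger (CH2Cl2, −78 → −30 °C), which should give 27 directly and leave the aryl methyl ether alone at this temperature. No new compound arises (entry F0).

Further compounds
F1 | step 14 | 5,7-bis(benzyloxy)-2-[(2R,3S)-7-(benzyloxy)-2-[4-(benzyloxy)-3-methoxyphenyl]-3-[(benzyloxy)methyl]-2,3-dihydro-1-benzofuran-5-yl]-2,3-dihydro-4H-chromen-4-one, mixture of C2' epimers | COc1cc([C@@H]2Oc3c(OCc4ccccc4)cc(C4CC(=O)c5c(OCc6ccccc6)cc(OCc6ccccc6)cc5O4)cc3[C@H]2COCc2ccccc2)ccc1OCc1ccccc1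
F2 | step 14 | (2R,4R)-5,7-bis(benzyloxy)-2-[(2R,3S)-7-(benzyloxy)-2-[4-(benzyloxy)-3-methoxyphenyl]-3-[(benzyloxy)methyl]-2,3-dihydro-1-benzofuran-5-yl]-3,4-dihydro-2H-chromen-4-ol | COc1cc([C@@H]2Oc3c(OCc4ccccc4)cc([C@H]4C[C@@H](O)c5c(OCc6ccccc6)cc(OCc6ccccc6)cc5O4)cc3[C@H]2COCc2ccccc2)ccc1OCc1ccccc1
F3 | step 13 | (2R,3S)-7-(benzyloxy)-2-[4-(benzyloxy)-3-methoxyphenyl]-3-[(benzyloxy)methyl]-2,3-dihydro-1-benzofuran-5-carbaldehyde | COc1cc([C@@H]2Oc3c(OCc4ccccc4)cc(C=O)cc3[C@H]2COCc2ccccc2)ccc1OCc1ccccc1
F4 | step 13 | 1-[2,4-bis(benzyloxy)-6-hydroxyphenyl]ethanone | CC(=O)c1c(O)cc(OCc2ccccc2)cc1OCc1ccccc1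
F5 | step 13 | (E)-1-[2,4-bis(benzyloxy)-6-hydroxyphenyl]-3-[(2R,3S)-7-(benzyloxy)-2-[4-(benzyloxy)-3-methoxyphenyl]-3-[(benzyloxy)methyl]-2,3-dihydro-1-benzofuran-5-yl]prop-2-en-1-one | COc1cc([C@@H]2Oc3c(OCc4ccccc4)cc(/C=C/C(=O)c4c(O)cc(OCc5ccccc5)cc4OCc4ccccc4)cc3[C@H]2COCc2ccccc2)ccc1OCc1ccccc1
F0 | step 15 | none | none
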